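**Retrosynthetic overview**
- Target 20 comes from the tribenzyl (2S)-flavanone 19 by BCl3 debenzylation. 19 comes from flavone 17 by an enantioselective CuH 1,4-reduction that sets C2.
- Ring C of 17 is opened at C2=C3. The route rests on this feature: O1 of ring C is a phenol oxygen of ring A and C2 bears only the phenyl group. O1–C2 can therefore be installed beforehand as a benzoate ester, C3 and C4 come from an acetyl group, and an acyl ylide at C3 closes the ring onto the ester carbonyl (16 → 17).
- Ylide 16 comes from bromoketone 14, benzoate 13 and phenol 11. The C8–CH2–C3' bridge is made earlier by adding pyranone 5 to the ortho-quinone methide released from Mannich base 8.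
- Ring order: the 2-pyranone ring is made first (enol silane of 3-pentanone plus malonyl dichloride), ring A is bought as 2,4,6-trihydroxyacetophenone, and ring C is closed last.

Key step: step 10

Assumption: the (S)-ligand in step 11 is written as the hand that delivers hydride to the Re face of C2. The sense of induction for a flavone with this substitution is to be confirmed on a small scale, and the (R)-ligand is used instead if the sense is opposite.

**Route**

Step 1
Reactants: 1 3-pentanone
Product: 2 3-(trimethylsilyloxy)pent-2-ene (E/Z mixture)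
Conditions: TMSCl, Et3N, DMF, 80 °C
Reagents that add atoms: chlorotrimethylsilane, C[Si](C)(C)Cl
Why: Thermodynamic O-silylation of the ketone enol (silyl enol ether formation) can give only one regioisomer from the symmetrical ketone, and the double-bond geometry is irrelevant because this carbon becomes an sp2 ring atom.

Step 2
Reactants: 2 3-(trimethylsilyloxy)pent-2-ene; 3 malonyl dichloride
Product: 5 6-ethyl-4-hydroxy-5-methyl-2H-pyran-2-one, via 4-methyl-3,5-dioxoheptanoyl chloride 4 (not isolated)
Conditions: Et2O, −78 °C → rt; evaporation and trituration without aqueous work-up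
Reagents that add atoms: none
Why: C-acylation of the enol silane by one acyl chloride terminus, followed by enol-lactonisation through the second (the known pyranone synthesis from enol silanes and malonyl dichloride), should give the 4-hydroxy-2-pyranone with the former ketone carbon as C6 and its α-carbon as C5.

Step 3
Reactants: 6 2,4,6-trihydroxyacetophenone
Product: 7 1-[2,4-bis(benzyloxy)-6-hydroxyphenyl]ethanone
Conditions: BnBr (2.1 equiv), K2CO3, DMF, rt
Reagents that add atoms: benzyl bromide, BrCc1ccccc1
Why: In this Williamson etherification the para OH and one ortho OH are alkylated, while the last ortho OH, hydrogen-bonded to the acetyl carbonyl, is the least acidic and least nucleophilic and is expected to stay free.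

Step 4
Reactants: 7 1-[2,4-bis(benzyloxy)-6-hydroxyphenyl]ethanone
Product: 8 1-[4,6-bis(benzyloxy)-3-[(dimethylamino)methyl]-2-hydroxyphenyl]ethanone
Conditions: CH2=NMe2+ I− (1.05 equiv), K2CO3, MeCN, rt
Reagents that add atoms: N,N-dimethylmethyleneiminium iodide (Eschenmoser's salt), C=[N+](C)C.[I-]
Why: Phenolic Mannich aminomethylation should occur at C3, ortho to the phenoxide oxygen (the site that halogen electrophiles also choose in 2-hydroxy-4,6-dialkoxyacetophenones), because C5 is shielded between two benzyloxy groups and K2CO3 does not enolise the acetyl methyl; the position is to be confirmed by NOE before going on.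

Step 5
Reactants: 8 1-[4,6-bis(benzyloxy)-3-[(dimethylamino)methyl]-2-hydroxyphenyl]ethanone; 5 6-ethyl-4-hydroxy-5-methyl-2H-pyran-2-one
Product: 10 3-[[3-acetyl-4,6-bis(benzyloxy)-2-hydroxyphenyl]methyl]-6-ethyl-4-hydroxy-5-methyl-2H-pyran-2-one, via ortho-quinone methide 9 (not isolated)
Conditions: 1,4-dioxane, 90 °C, N2 sweep
Reagents that add atoms: none
Why: The acidic pyranone protonates the amine, thermal loss of Me2NH releases ortho-quinone methide 9, and Michael addition of pyranone C3 with rearomatisation forms the methylene bridge (alkylation of a cyclic 1,3-dicarbonyl by a phenolic Mannich base); the pyranone never meets free formaldehyde, so the bis(pyranonyl)methane cannot form.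

Step 6
Reactants: 10 3-[[3-acetyl-4,6-bis(benzyloxy)-2-hydroxyphenyl]methyl]-6-ethyl-4-hydroxy-5-methyl-2H-pyran-2-one
Product: 11 3-[[3-acetyl-4,6-bis(benzyloxy)-2-hydroxyphenyl]methyl]-4-(benzyloxy)-6-ethyl-5-methyl-2H-pyran-2-one
Conditions: BnBr (1.1 equiv), K2CO3 (1.1 equiv), acetone, 40 °C
Reagents that add atoms: benzyl bromide, BrCc1ccccc1
Why: Williamson O-alkylation of the pyranone enolate (pKa about 5) is expected to be selective, since one equivalent of base leaves the chelated phenol untouched as in step 3 and the substituted C3 disfavours C-alkylation; the 2-benzyloxy-4-pyranone isomer is the foreseeable minor by-product, to be removed by chromatography.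

Step 7
Reactants: 11 3-[[3-acetyl-4,6-bis(benzyloxy)-2-hydroxyphenyl]methyl]-4-(benzyloxy)-6-ethyl-5-methyl-2H-pyran-2-one; 12 benzoyl chloride
Product: 13 2-acetyl-3,5-bis(benzyloxy)-6-[[4-(benzyloxy)-6-ethyl-5-methyl-2-oxo-2H-pyran-3-yl]methyl]phenyl benzoate
Conditions: Et3N, DMAP (cat.), CH2Cl2, 0 °C → rt
Reagents that add atoms: none
Why: DMAP-catalysed O-acylation should benzoylate the hindered, chelated phenol, and with no strong base present the ketone is not enolised, so no Baker–Venkataraman acyl shift is expected.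

Step 8
Reactants: 13 2-acetyl-3,5-bis(benzyloxy)-6-[[4-(benzyloxy)-6-ethyl-5-methyl-2-oxo-2H-pyran-3-yl]methyl]phenyl benzoate
Product: 14 3,5-bis(benzyloxy)-2-[[4-(benzyloxy)-6-ethyl-5-methyl-2-oxo-2H-pyran-3-yl]methyl]-6-(bromoacetyl)phenyl benzoate
Conditions: CuBr2 (2 equiv), EtOAc/CHCl3, reflux
Reagents that add atoms: copper dibromide, Br[Cu]Br
Why: α-Bromination of an aryl methyl ketone by CuBr2 proceeds through the copper-bound enol and is known to favour the side chain over the ring in hydroxy- and alkoxyacetophenones, and the HBr formed is driven out of the boiling solvent before it can attack the benzyl ethers.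

Step 9
Reactants: 14 3,5-bis(benzyloxy)-2-[[4-(benzyloxy)-6-ethyl-5-methyl-2-oxo-2H-pyran-3-yl]methyl]-6-(bromoacetyl)phenyl benzoate
Product: 16 3,5-bis(benzyloxy)-2-[[4-(benzyloxy)-6-ethyl-5-methyl-2-oxo-2H-pyran-3-yl]methyl]-6-[(triphenylphosphoranylidene)acetyl]phenyl benzoate, via phosphonium bromide 15 (not isolated)
Conditions: PPh3, toluene, rt; then aq. Na2CO3, CH2Cl2, 0 °C
Reagents that add atoms: triphenylphosphine, c1ccc(cc1)P(c1ccccc1)c1ccccc1
Why: SN2 quaternisation of the primary phenacyl bromide, then deprotonation of the acidic phenacylphosphonium salt by carbonate, should give the stabilised acyl ylide; the cold two-phase treatment is meant to spare the benzoate and prevent early cyclisation, and the crude ylide is used at once.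

Step 10
Reactants: 16 3,5-bis(benzyloxy)-2-[[4-(benzyloxy)-6-ethyl-5-methyl-2-oxo-2H-pyran-3-yl]methyl]-6-[(triphenylphosphoranylidene)acetyl]phenyl benzoate
Product: 17 5,7-bis(benzyloxy)-8-[[4-(benzyloxy)-6-ethyl-5-methyl-2-oxo-2H-pyran-3-yl]methyl]-2-phenyl-4H-chromen-4-one
Conditions: toluene, 110 °C, N2
Reagents that add atoms: none
Why: On heating, the nucleophilic ylide carbon (C3) adds to the carbonyl carbon of the neighbouring benzoate (C2) to give a betaine/oxaphosphetane that collapses with loss of Ph3PO, so the C2=C3 bond and ring C of the flavone arise in one operation. The closest known reaction type is the intramolecular Wittig olefination of ester carbonyls by ortho-acyloxyphenacylidene phosphoranes, an established entry to chromones and flavones. Ring C closes in a 6-exo-trig mode (attack on a carbonyl carbon whose C=O lies outside the forming ring), and no stereocentre is created because C2 and C3 end as sp2 carbons of the γ-pyranone. The step needs chemoselectivity for the benzoate over the lactone carbonyl C2' of the 2-pyranone, and geometry secures it: only the benzoate carbonyl stands in a 1,6-relationship to the ylide carbon, while the lactone lies out of reach across the methylene bridge and is a deactivated vinylogous carbonate. It also needs olefination to win over acyl transfer (loss of phenoxide from the tetrahedral adduct, which would C-benzoylate the ylide). The base-free, non-polar, hot medium should favour olefination because P–O bond formation drains the adduct irreversibly, and the three benzyl ethers are inert to these neutral conditions.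

Step 11
Reactants: 17 5,7-bis(benzyloxy)-8-[[4-(benzyloxy)-6-ethyl-5-methyl-2-oxo-2H-pyran-3-yl]methyl]-2-phenyl-4H-chromen-4-one
Product: 19 (2S)-5,7-bis(benzyloxy)-8-[[4-(benzyloxy)-6-ethyl-5-methyl-2-oxo-2H-pyran-3-yl]methyl]-2-phenyl-2,3-dihydro-4H-chromen-4-one, via enol silane 18 (not isolated)
Conditions: Cu(OAc)2 (5 mol%), (S)-DTBM-SEGPHOS (5.5 mol%), (MeO)2MeSiH, toluene, 0 °C → rt; then MeOH, AcOH (cat.), 0 °C
Reagents that add atoms: none
Why: Asymmetric conjugate reduction by a bisphosphine-ligated CuH (a hydride of monovalent copper, formed from Cu(OAc)2 and the silane) is established for β,β-disubstituted enones including 2-substituted chromones: the chiral ligand directs hydride to the Re face of C2 to set (2S), the copper enolate is trapped as enol silane 18 (which cannot open by retro-oxa-Michael reaction) until mild methanolysis releases the ketone, and the fully substituted, donor-deactivated 2-pyranone is not expected to accept hydride.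

Step 12
Reactants: 19 (2S)-5,7-bis(benzyloxy)-8-[[4-(benzyloxy)-6-ethyl-5-methyl-2-oxo-2H-pyran-3-yl]methyl]-2-phenyl-2,3-dihydro-4H-chromen-4-one
Product: 20 (2S)-8-[(6-ethyl-4-hydroxy-5-methyl-2-oxo-2H-pyran-3-yl)methyl]-5,7-dihydroxy-2-phenyl-2,3-dihydro-4H-chromen-4-one
Conditions: BCl3 (1 M in CH2Cl2), C6HMe5, CH2Cl2, −78 °C; then H2O
Reagents that add atoms: none
Why: Lewis-acid cleavage of the two aryl benzyl ethers and the vinylogous benzyl ester ether should proceed with pentamethylbenzene capturing each benzyl cation by Friedel–Crafts alkylation, so ring A is not C-benzylated, and the cold, non-basic, non-reducing conditions should leave C2 (no enolate-driven ring opening) and the pyranone untouched.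

**Compound list**

1 | 3-pentanone | CCC(=O)CC | starting material
2 | 3-(trimethylsilyloxy)pent-2-ene (E/Z mixture) | CC=C(CC)O[Si](C)(C)C | intermediate
3 | malonyl dichloride | O=C(Cl)CC(=O)Cl | starting material
4 | 4-methyl-3,5-dioxoheptanoyl chloride (not isolated) | CCC(=O)C(C)C(=O)CC(=O)Cl | intermediate
5 | 6-ethyl-4-hydroxy-5-methyl-2H-pyran-2-one | CCc1oc(=O)cc(O)c1C | intermediate
6 | 2,4,6-trihydroxyacetophenone | CC(=O)c1c(O)cc(O)cc1O | starting material
7 | 1-[2,4-bis(benzyloxy)-6-hydroxyphenyl]ethanone | CC(=O)c1c(O)cc(OCc2ccccc2)cc1OCc1ccccc1 | intermediate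
8 | 1-[4,6-bis(benzyloxy)-3-[(dimethylamino)methyl]-2-hydroxyphenyl]ethanone | CC(=O)c1c(O)c(CN(C)C)c(OCc2ccccc2)cc1OCc1ccccc1 | intermediate
9 | 2-acetyl-3,5-bis(benzyloxy)-6-methylidenecyclohexa-2,4-dien-1-one (ortho-quinone methide, not isolated) | CC(=O)C1=C(OCc2ccccc2)C=C(OCc2ccccc2)C(=C)C1=O | intermediate
10 | 3-[[3-acetyl-4,6-bis(benzyloxy)-2-hydroxyphenyl]methyl]-6-ethyl-4-hydroxy-5-methyl-2H-pyran-2-one | CCc1oc(=O)c(Cc2c(O)c(C(C)=O)c(OCc3ccccc3)cc2OCc2ccccc2)c(O)c1C | intermediate
11 | 3-[[3-acetyl-4,6-bis(benzyloxy)-2-hydroxyphenyl]methyl]-4-(benzyloxy)-6-ethyl-5-methyl-2H-pyran-2-one | CCc1oc(=O)c(Cc2c(O)c(C(C)=O)c(OCc3ccccc3)cc2OCc2ccccc2)c(OCc2ccccc2)c1C | intermediate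
12 | benzoyl chloride | O=C(Cl)c1ccccc1 | starting material
13 | 2-acetyl-3,5-bis(benzyloxy)-6-[[4-(benzyloxy)-6-ethyl-5-methyl-2-oxo-2H-pyran-3-yl]methyl]phenyl benzoate | CCc1oc(=O)c(Cc2c(OC(=O)c3ccccc3)c(C(C)=O)c(OCc3ccccc3)cc2OCc2ccccc2)c(OCc2ccccc2)c1C | intermediate
14 | 3,5-bis(benzyloxy)-2-[[4-(benzyloxy)-6-ethyl-5-methyl-2-oxo-2H-pyran-3-yl]methyl]-6-(bromoacetyl)phenyl benzoate | CCc1oc(=O)c(Cc2c(OC(=O)c3ccccc3)c(C(=O)CBr)c(OCc3ccccc3)cc2OCc2ccccc2)c(OCc2ccccc2)c1C | intermediate
15 | [2-[2-(benzoyloxy)-4,6-bis(benzyloxy)-3-[[4-(benzyloxy)-6-ethyl-5-methyl-2-oxo-2H-pyran-3-yl]methyl]phenyl]-2-oxoethyl]triphenylphosphonium bromide (not isolated) | CCc1oc(=O)c(Cc2c(OC(=O)c3ccccc3)c(C(=O)C[P+](c3ccccc3)(c3ccccc3)c3ccccc3)c(OCc3ccccc3)cc2OCc2ccccc2)c(OCc2ccccc2)c1C.[Br-] | intermediate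
16 | 3,5-bis(benzyloxy)-2-[[4-(benzyloxy)-6-ethyl-5-methyl-2-oxo-2H-pyran-3-yl]methyl]-6-[(triphenylphosphoranylidene)acetyl]phenyl benzoate | O=C(C=P(c1ccccc1)(c1ccccc1)c1ccccc1)c1c(OCc2ccccc2)cc(OCc2ccccc2)c(Cc2c(OCc3ccccc3)c(C)c(CC)oc2=O)c1OC(=O)c1ccccc1 | intermediate
17 | 5,7-bis(benzyloxy)-8-[[4-(benzyloxy)-6-ethyl-5-methyl-2-oxo-2H-pyran-3-yl]methyl]-2-phenyl-4H-chromen-4-one | CCc1oc(=O)c(Cc2c(OCc3ccccc3)cc(OCc3ccccc3)c3c2oc(-c2ccccc2)cc3=O)c(OCc2ccccc2)c1C | intermediate
18 | (2S)-5,7-bis(benzyloxy)-8-[[4-(benzyloxy)-6-ethyl-5-methyl-2-oxo-2H-pyran-3-yl]methyl]-4-[dimethoxy(methyl)silyl]oxy-2-phenyl-2H-chromene (not isolated) | CCc1oc(=O)c(Cc2c(OCc3ccccc3)cc(OCc3ccccc3)c3c2O[C@H](c2ccccc2)C=C3O[Si](C)(OC)OC)c(OCc2ccccc2)c1C | intermediate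
19 | (2S)-5,7-bis(benzyloxy)-8-[[4-(benzyloxy)-6-ethyl-5-methyl-2-oxo-2H-pyran-3-yl]methyl]-2-phenyl-2,3-dihydro-4H-chromen-4-one | CCc1oc(=O)c(Cc2c(OCc3ccccc3)cc(OCc3ccccc3)c3c2O[C@H](c2ccccc2)CC3=O)c(OCc2ccccc2)c1C | intermediate
20 | (2S)-8-[(6-ethyl-4-hydroxy-5-methyl-2-oxo-2H-pyran-3-yl)methyl]-5,7-dihydroxy-2-phenyl-2,3-dihydro-4H-chromen-4-one | CCc1oc(=O)c(Cc2c(O)cc(O)c3c2O[C@H](c2ccccc2)CC3=O)c(O)c1C | target

**Step count and risks**

Total step count: 12. Longest linear sequence: 10 steps (6 → 20 through steps 3–12; the pyranone branch through steps 1, 2 and 5–12 is equally long).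

Steps most likely to fail:

1. Step 10 (ring closure). The risk is acyl transfer overtaking olefination: the tetrahedral adduct may expel the phenoxide and C-benzoylate the ylide, or cyclisation may be slow because the acyl group, flanked by two ortho substituents, is twisted out of the ring plane. The fallback sets out from benzoate 13 and uses the acyl shift deliberately. LiN(SiMe3)2 in THF at −78 → 0 °C should bring about the Baker–Venkataraman O→C benzoyl migration to 1-[2,4-bis(benzyloxy)-5-[[4-(benzyloxy)-6-ethyl-5-methyl-2-oxo-2H-pyran-3-yl]methyl]-6-hydroxyphenyl]-3-phenylpropane-1,3-dione F1. Cyclodehydration with catalytic p-TsOH in toluene at 80 °C then closes ring C at O1–C2, and the route is rejoined at flavone 17; steps 8 and 9 are bypassed.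

2. Step 11 (asymmetric reduction). The risk is sluggish hydride transfer to an enone deactivated by the ring oxygen and two alkoxy donors, together with poor facial selectivity or over-reduction at C4. The fallback sets out from flavone 17. Asymmetric hydrogenation with a chiral ruthenium N-heterocyclic carbene catalyst (from [Ru(cod)(2-methylallyl)2], a chiral N,N'-bis(1-arylethyl)imidazolinium tetrafluoroborate and KOt-Bu, under H2 pressure), a method known for flavones, should reduce C2=C3 and in part the ketone. The product would be (2S)-5,7-bis(benzyloxy)-8-[[4-(benzyloxy)-6-ethyl-5-methyl-2-oxo-2H-pyran-3-yl]methyl]-2-phenylchroman-4-ol F2 (C4 epimers, cis expected to predominate). Oxidation of the alcohol with Dess–Martin periodinane in CH2Cl2 returns the route to flavanone 19.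

3. Step 8 (α-bromination). The risk is bromination of the one remaining aryl C–H between the two benzyloxy groups, or loss of a benzyl ether to the HBr set free. The fallback sets out from benzoate 13. Soft enolisation with TMSOTf and Et3N in CH2Cl2 at −20 °C (no free enolate, hence no acyl shift) should give 3,5-bis(benzyloxy)-2-[[4-(benzyloxy)-6-ethyl-5-methyl-2-oxo-2H-pyran-3-yl]methyl]-6-[1-(trimethylsilyloxy)ethenyl]phenyl benzoate F3. N-Bromosuccinimide in THF at −78 °C then delivers bromine to the enol carbon without forming acid, and the route is rejoined at bromoketone 14.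

**Further compounds**

F1 | step 10 | 1-[2,4-bis(benzyloxy)-5-[[4-(benzyloxy)-6-ethyl-5-methyl-2-oxo-2H-pyran-3-yl]methyl]-6-hydroxyphenyl]-3-phenylpropane-1,3-dione | CCc1oc(=O)c(Cc2c(O)c(C(=O)CC(=O)c3ccccc3)c(OCc3ccccc3)cc2OCc2ccccc2)c(OCc2ccccc2)c1C
F2 | step 11 | (2S)-5,7-bis(benzyloxy)-8-[[4-(benzyloxy)-6-ethyl-5-methyl-2-oxo-2H-pyran-3-yl]methyl]-2-phenylchroman-4-ol (C4 epimers) | CCc1oc(=O)c(Cc2c(OCc3ccccc3)cc(OCc3ccccc3)c3c2O[C@H](c2ccccc2)CC3O)c(OCc2ccccc2)c1C
F3 | step 8 | 3,5-bis(benzyloxy)-2-[[4-(benzyloxy)-6-ethyl-5-methyl-2-oxo-2H-pyran-3-yl]methyl]-6-[1-(trimethylsilyloxy)ethenyl]phenyl benzoate | CCc1oc(=O)c(Cc2c(OC(=O)c3ccccc3)c(C(=C)O[Si](C)(C)C)c(OCc3ccccc3)cc2OCc2ccccc2)c(OCc2ccccc2)c1C
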